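**Strategy**

Numbering: lactone O-CH = C13, lactone-bearing CH = C14, then C1 (CH2), C2 (CHOH), C3 (CMe-OAc), C4, C5, C6=C7(Me), C8, C9, C10=C11(Me), C12 (CHOAc). C15(=C17H2) and C16 (C=O) are the lactone carbons on C14.
Enabling feature: ring atoms C12-C13-C14-C1-C2-C3, the methyl on C3 and the C15/C16/C17 unit on C14 make up a p-menthane six-membered ring that lacks only its C12-C3 bond. Oxygen sits on C12, C13, C2 and C3, the positions an enone can functionalise, so these ten carbons can be cut out of carvone.
Retrosynthesis: cut the lactone O-C16 bond, the ring bond C11-C12, the alkene C10=C11 and the bond C3-C4. Re-joining C12-C3 then gives a cyclohexene oxide that traces back to (S)-carvone.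
Forward: the carvone ring is oxygenated, transposed, epoxidised and cleaved to a chain (C12 aldehyde, C3 methyl ketone). The C4-C10 chain is attached at C3-C4, C11 is added by iodo-olefination, the 14-membered ring closes at C11-C12, and the γ-lactone closes last.
Stereochemistry: C14 is the carvone centre. C13 and C2 are set on the six-membered ring anti to the C14 side chain, C3 by Cram-chelate addition next to C2-OPMB, and C12 by Felkin-Anh addition next to C13-OTBS. Z-C6=C7 comes from the cis geometry locked in a dihydrofuran, and Z-C10=C11 from a Stork-Zhao olefination.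

Key step: step 10

Assumption: both trisubstituted ring alkenes are taken exactly as written in the SMILES, that is both Z, with the two ring carbons cis on each double bond.
Abbreviations: TBS = tert-butyldimethylsilyl, TES = triethylsilyl, PMB = 4-methoxybenzyl, Piv = pivaloyl. "Route numbering" is the numbering defined above.

Step 1
Reactants: 1 (S)-(+)-carvone
Product: 2 (5S)-5-(3-chloroprop-1-en-2-yl)-2-methylcyclohex-2-en-1-one (10-chlorocarvone)
Conditions: Ca(OCl)2, solid CO2, CH2Cl2-H2O, 0 °C
Reagents that add atoms: calcium hypochlorite, [Ca+2].[O-]Cl.[O-]Cl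
Why: Ene-type allylic chlorination by hypochlorous acid attacks the electron-rich 1,1-disubstituted alkene, leaves the electron-poor enone alone and regenerates the exocyclic methylene, as is well known for carvone itself; the C5 centre (future C14) is untouched.

Step 2
Reactants: 2 10-chlorocarvone
Product: 4 (5S)-5-(3-hydroxyprop-1-en-2-yl)-2-methylcyclohex-2-en-1-one (10-hydroxycarvone), via 10-acetoxycarvone 3 (not isolated)
Conditions: KOAc, Bu4NI (cat.), DMF, 50 °C; then MeOH, K2CO3 (cat.), 0 °C → rt
Reagents that add atoms: potassium acetate, CC(=O)[O-].[K+]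
Why: SN2 displacement of the primary allylic chloride by acetate followed by carbonate-catalysed transesterification is the standard halide-to-alcohol exchange and spares the enone the hydroxide that direct hydrolysis would need.

Step 3
Reactants: 4 10-hydroxycarvone
Product: 5 (5S)-5-[3-(TBSO)prop-1-en-2-yl]-2-methylcyclohex-2-en-1-one
Conditions: TBSCl, imidazole, CH2Cl2, 0 °C → rt
Reagents that add atoms: tert-butyldimethylsilyl chloride, CC(C)(C)[Si](C)(C)Cl
Why: Routine imidazole-promoted silylation of a primary allylic alcohol, which also shuts off oxa-Michael addition of this oxygen to the enone in the basic steps that follow.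

Step 4
Reactants: 5 10-(TBSO)carvone
Product: 7 (5R,6R)-6-hydroxy-5-[3-(TBSO)prop-1-en-2-yl]-2-methylcyclohex-2-en-1-one (OH trans to the side chain), via lithium dienolate 6 (not isolated)
Conditions: LDA, THF, -78 °C; then 3-phenyl-2-(phenylsulfonyl)oxaziridine, -78 °C
Reagents that add atoms: 3-phenyl-2-(phenylsulfonyl)oxaziridine, O=S(=O)(N1OC1c1ccccc1)c1ccccc1
Why: Kinetic deprotonation of the cyclohexenone occurs at the α' carbon C6 to give the cross-conjugated dienolate, and Davis enolate hydroxylation takes place on the face opposite the adjacent C5 side chain, which sets the future C13 as the trans ketol.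

Step 5
Reactants: 7 trans-6-hydroxy-10-(TBSO)carvone
Product: 8 (5R,6R)-6-(TBSO)-5-[3-(TBSO)prop-1-en-2-yl]-2-methylcyclohex-2-en-1-one
Conditions: TBSOTf, 2,6-lutidine, CH2Cl2, -78 → 0 °C
Reagents that add atoms: tert-butyldimethylsilyl triflate, CC(C)(C)[Si](C)(C)OS(=O)(=O)C(F)(F)F
Why: A silyl triflate with a hindered pyridine base silylates the secondary ketol quickly at low temperature, before enediol tautomerisation can scramble C6.

Step 6
Reactants: 8 bis(silyloxy) enone
Product: 9 (1S,3R,4R,6S)-3-(TBSO)-4-[3-(TBSO)prop-1-en-2-yl]-1-methyl-7-oxabicyclo[4.1.0]heptan-2-one (oxirane anti to the side chain)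
Conditions: 30% H2O2, NaOH (cat.), MeOH, 0 °C
Reagents that add atoms: hydrogen peroxide, OO
Why: Weitz-Scheffer epoxidation touches only the electron-poor alkene, and axial attack of hydroperoxide on the half-chair that holds both ring substituents equatorial places the oxirane anti to the side chain as in carvone itself, which sets the future C2; the trans-diequatorial silyloxy/side-chain pair is also the thermodynamic one, so base cannot erode it.

Step 7
Reactants: 9 epoxy ketone
Product: 11 (1S,4S,5R)-4-(TBSO)-5-[3-(TBSO)prop-1-en-2-yl]-2-methylcyclohex-2-en-1-ol (ring alkene now C12=C3 with free C2-OH), via epoxy hydrazone 10 (not isolated)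
Conditions: N2H4·H2O, AcOH (cat.), MeOH, 0 °C → rt
Reagents that add atoms: none
Why: Wharton transposition, in which the hydrazone opens the oxirane to an alkenyl diazene that loses N2, moves the alkene to C12=C3 and frees the C2 hydroxyl with retention because the C2-O bond is never broken, while β-loss of the C13 silyloxy group would demand a six-membered allene.

Step 8
Reactants: 11 transposed allylic alcohol
Product: 12 (1S,2S,4R,5R,6R)-5-(TBSO)-4-[3-(TBSO)prop-1-en-2-yl]-1-methyl-7-oxabicyclo[4.1.0]heptan-2-ol (oxirane syn to OH)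
Conditions: VO(acac)2 (cat.), t-BuOOH, CH2Cl2, 0 °C → rt
Reagents that add atoms: tert-butyl hydroperoxide, CC(C)(C)OO
Why: Vanadium-catalysed hydroxyl-directed epoxidation marks only the alkene of the allylic alcohol, syn to the pseudoaxial C2-OH, and ignores the exocyclic alkene whose oxygen is silylated; the two new oxirane centres are erased in step 10, so their configuration is of no consequence.

Step 9
Reactants: 12 epoxy alcohol
Product: 13 (1S,2S,4R,5R,6R)-5-(TBSO)-4-[3-(TBSO)prop-1-en-2-yl]-2-(PMBO)-1-methyl-7-oxabicyclo[4.1.0]heptane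
Conditions: 2-(4-methoxybenzyloxy)-4-methylquinoline, MeOTf, MgO, PhCF3, 0 °C → rt
Reagents that add atoms: 2-(4-methoxybenzyloxy)-4-methylquinoline, COc1ccc(COc2cc(C)c3ccccc3n2)cc1
Why: Benzyl transfer from the N-methylated 2-benzyloxyquinolinium salt formed in situ runs under MgO-buffered neutral conditions, so neither an alkoxide (silyl migration) nor a Brønsted acid (oxirane opening) is present, and the PMB ether is chosen because it chelates magnesium in step 16 and leaves oxidatively at the end.

Step 10
Reactants: 13 PMB-protected ring epoxide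
Product: 15 (2R,3R,5S)-2-(TBSO)-3-[3-(TBSO)prop-1-en-2-yl]-5-(PMBO)-6-oxoheptanal (C12 aldehyde / C3 methyl ketone), via trans-diol 14 (not isolated)
Conditions: H5IO6, THF-Et2O, 0 °C → rt
Reagents that add atoms: periodic acid, OI(=O)(O)(O)(O)O
Why: Periodic acid protonates the trisubstituted oxirane, water carried by the reagent opens it at tertiary C3 to the trans-diol 14, the diol is taken up as a five-membered cyclic periodate ester, and this ester fragments in a concerted electron shift that breaks C12-C3 and releases iodic acid. The closest known reaction type is the one-pot periodic acid (Malaprade-type) cleavage of terpene-derived trisubstituted cyclohexene oxides such as limonene oxide to 1,6-keto aldehydes. No bond is formed and no ring is closed, since the carbocycle and the oxirane are both opened and leave C12 as an aldehyde and C3 as a methyl ketone at the two ends of one chain. No stereocentre is created; C13, C14 and C2 are carried over unchanged and both oxirane centres vanish. The step needs cleavage of a single C-C bond without attack on the 1,1-disubstituted alkene and without epimerisation of the two α-alkoxy carbonyl centres. This is secured because step 8 placed the only oxirane exactly on C12-C3, the capped oxygens on C2 and C13 leave no second glycol for periodate, and the medium is cold and non-basic.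

Step 11
Reactants: 15 keto aldehyde
Product: 16 (3S,5R,6R)-6-(TBSO)-5-[3-(TBSO)prop-1-en-2-yl]-7-hydroxy-3-(PMBO)heptan-2-one
Conditions: LiAlH(Ot-Bu)3, THF, -78 → -40 °C
Reagents that add atoms: none
Why: Chemoselective hydride reduction, in which the bulky tri-tert-butoxyaluminium hydride reduces an aldehyde much faster than a ketone in the cold, while the weakly basic aluminate keeps the C13 silyl group from migrating to the new primary oxygen.

Step 12
Reactants: 16 hydroxy ketone
Product: 17 (2R,3R,5S)-2-(TBSO)-3-[3-(TBSO)prop-1-en-2-yl]-5-(PMBO)-6-oxoheptyl pivalate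
Conditions: PivCl, pyridine, DMAP (cat.), CH2Cl2, 0 °C
Reagents that add atoms: pivaloyl chloride, CC(C)(C)C(=O)Cl
Why: Standard DMAP-assisted acylation of a primary alcohol gives an ester hindered enough to survive the organomagnesium addition at -78 °C and orthogonal to the silyl and PMB ethers.

Step 13
Reactants: 18 3-bromopropan-1-ol
Product: 19 (3-bromopropoxy)triethylsilane
Conditions: TESCl, imidazole, CH2Cl2, 0 °C
Reagents that add atoms: triethylsilyl chloride, CC[Si](CC)(CC)Cl
Why: Routine silylation, with TES chosen because it can later be taken off in the presence of the TBS ethers.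

Step 14
Reactants: 19 (3-bromopropoxy)triethylsilane, 20 5-methyl-2,3-dihydrofuran
Product: 22 (Z)-4-methyl-7-(triethylsilyloxy)hept-3-en-1-ol, via Grignard reagent 21 (not isolated)
Conditions: Mg, THF, 40 °C; then 20, NiCl2(dppp) (5 mol %), toluene, 70 °C
Reagents that add atoms: none
Why: Nickel-catalysed cross-coupling of a Grignard reagent with a cyclic enol ether (Wenkert-type C-O activation) replaces the ring oxygen on C7 by the alkyl group with retention, so the cis relation of oxygen and ring CH2 in the dihydrofuran becomes the Z geometry of C6=C7; the chelating diphosphine is chosen to disfavour β-hydride elimination from the alkylnickel species.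

Step 15
Reactants: 22 (Z)-homoallylic alcohol
Product: 23 (Z)-triethyl[(7-iodo-4-methylhept-4-en-1-yl)oxy]silane (C4 to C10)
Conditions: I2, PPh3, imidazole, CH2Cl2, 0 °C
Reagents that add atoms: iodine, II
Why: Appel-type iodination of a primary alcohol under imidazole buffering tolerates the TES ether and cannot affect the alkene geometry.

Step 16
Reactants: 23 (Z)-homoallylic iodide, 17 methyl ketone pivalate
Product: 26 (2R,3R,5S,6S,9Z)-2-(TBSO)-3-[3-(TBSO)prop-1-en-2-yl]-6-hydroxy-5-(PMBO)-6,10-dimethyl-13-(TESO)tridec-9-en-1-yl pivalate, via homoallyllithium 24 (not isolated), via homoallylmagnesium bromide 25 (not isolated)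
Conditions: 23, t-BuLi (2 equiv), Et2O, -78 °C; MgBr2·OEt2, -78 → 0 °C; then 17, CH2Cl2, -78 °C
Reagents that add atoms: none
Why: Lithium-iodine exchange and transmetallation give the homoallylmagnesium bromide, which adds to the α-alkoxy methyl ketone under Cram-chelate control, magnesium bridging the carbonyl and PMB oxygens and the nucleophile entering past the C2 hydrogen, to set the 2,3-syn (3S) tertiary alcohol while the pivalate is inert at -78 °C.

Step 17
Reactants: 26 C3 tertiary alcohol
Product: 27 (2R,3R,5S,6S,9Z)-2-(TBSO)-3-[3-(TBSO)prop-1-en-2-yl]-6,13-dihydroxy-5-(PMBO)-6,10-dimethyltridec-9-en-1-yl pivalate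
Conditions: PPTS (cat.), MeOH-CH2Cl2, 0 °C
Reagents that add atoms: none
Why: Mild acid-catalysed methanolysis separates the primary TES ether from the TBS ethers through their large difference in solvolysis rate.

Step 18
Reactants: 27 C10 primary alcohol
Product: 28 (2R,3R,5S,6S,9Z)-2-(TBSO)-3-[3-(TBSO)prop-1-en-2-yl]-6-hydroxy-5-(PMBO)-6,10-dimethyl-13-oxotridec-9-en-1-yl pivalate
Conditions: TEMPO (cat.), PhI(OAc)2, CH2Cl2, rt
Reagents that add atoms: none
Why: Oxoammonium (TEMPO) oxidation is selective for the primary alcohol, stops at the aldehyde and leaves the tertiary alcohol, the PMB ether and the alkenes alone.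

Step 19
Reactants: 28 C10 aldehyde, 29 ethyltriphenylphosphonium iodide
Product: 33 (2R,3R,5S,6S,9Z,13Z)-2-(TBSO)-3-[3-(TBSO)prop-1-en-2-yl]-6-hydroxy-14-iodo-5-(PMBO)-6,10-dimethylpentadeca-9,13-dien-1-yl pivalate, via ethylidene ylide 30 (not isolated), via iodoethylphosphonium iodide 31 (not isolated), via iodoethylidene ylide 32 (not isolated)
Conditions: 29, n-BuLi, THF, 0 °C → rt; I2, -78 °C; NaHMDS, -20 °C; then 28, -78 °C
Reagents that add atoms: iodine, II
Why: Stork-Zhao-type Wittig olefination with the α-iodoethylidene ylide gives the (Z)-2-iodoalk-2-ene under kinetic control with iodine cis to the chain, the geometry that puts C9 and C12 cis once iodine is exchanged for C12, and the ylide is not basic enough to deprotonate the tertiary alcohol.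

Step 20
Reactants: 33 vinyl iodide pivalate
Product: 34 (2R,3R,5S,6S,9Z,13Z)-2-(TBSO)-3-[3-(TBSO)prop-1-en-2-yl]-14-iodo-5-(PMBO)-6,10-dimethylpentadeca-9,13-diene-1,6-diol
Conditions: DIBAL-H, CH2Cl2, -78 °C
Reagents that add atoms: none
Why: Reductive ester cleavage with DIBAL-H in the cold removes the pivalate without a free alkoxide base, so the C13 silyl group stays in place and the alkenyl iodide, silyl ethers and PMB ether are untouched.

Step 21
Reactants: 34 C12 primary alcohol
Product: 35 (2R,3R,5S,6S,9Z,13Z)-2-(TBSO)-3-[3-(TBSO)prop-1-en-2-yl]-6-hydroxy-14-iodo-5-(PMBO)-6,10-dimethylpentadeca-9,13-dienal (seco vinyl iodide aldehyde)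
Conditions: Dess-Martin periodinane, CH2Cl2, 0 °C → rt
Reagents that add atoms: none
Why: Dess-Martin oxidation converts the hindered primary alcohol into the α-silyloxy aldehyde under non-basic conditions that do not epimerise C13, and the tertiary alcohol cannot be oxidised.

Step 22
Reactants: 35 seco vinyl iodide aldehyde
Product: 37 (2S,3S,12S,13R,14R,6Z,10Z)-13-(TBSO)-14-[3-(TBSO)prop-1-en-2-yl]-2-(PMBO)-3,7,11-trimethylcyclotetradeca-6,10-diene-3,12-diol (route numbering), via alkenylchromium dichloride 36 (not isolated)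
Conditions: CrCl2 (excess), NiCl2 (cat.), DMSO-THF, high dilution, rt
Reagents that add atoms: none
Why: Intramolecular Nozaki-Hiyama-Kishi reaction, in which nickel-mediated formation of the alkenylchromium(III) species keeps the Z geometry, the addition is aldehyde-selective and tolerates the free tertiary alcohol, dilution favours the 14-membered ring, and polar Felkin-Anh attack anti to the C13 silyloxy group should give the 12,13-anti (12S) carbinol.

Step 23
Reactants: 37 macrocyclic diol
Product: 38 (2S,3S,12S,13R,14R,6Z,10Z)-13-(TBSO)-14-[3-(TBSO)prop-1-en-2-yl]-2-(PMBO)-3,7,11-trimethylcyclotetradeca-6,10-diene-3,12-diyl diacetate (route numbering)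
Conditions: Ac2O (excess), Et3N, DMAP, CH2Cl2, rt → 40 °C
Reagents that add atoms: acetic anhydride, CC(=O)OC(C)=O
Why: DMAP-catalysed acylation with excess anhydride acetylates the secondary allylic alcohol at once and the hindered tertiary alcohol on gentle warming, and the basic medium avoids ionisation of the allylic acetate.

Step 24
Reactants: 38 diacetate bis(silyl ether)
Product: 39 (2S,3S,12S,13R,14R,6Z,10Z)-13-hydroxy-14-(3-hydroxyprop-1-en-2-yl)-2-(PMBO)-3,7,11-trimethylcyclotetradeca-6,10-diene-3,12-diyl diacetate (route numbering)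
Conditions: HF·pyridine, pyridine-THF, 0 °C → rt
Reagents that add atoms: none
Why: Fluoride desilylation in a weakly acidic medium cleaves both TBS ethers while suppressing the base-induced acetyl shift from C12-O to the freed C13-OH.

Step 25
Reactants: 39 C13/C16 diol
Product: 42 (2S,3S,12S,13R,14R,6Z,10Z)-3,12-diacetoxy-2-(PMBO)cembra-6,10,15(17)-trien-16,13-olide (route numbering; C2-O-PMB ether of the target), via hydroxy enal 40 (not isolated), via lactol 41 (not isolated)
Conditions: activated MnO2 (excess), CH2Cl2, rt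
Reagents that add atoms: none
Why: Manganese dioxide oxidises only the allylic primary alcohol, the enal is trapped by C13-OH as a five-membered lactol, and this is oxidised on to the α-methylene-γ-butyrolactone, the standard oxidative lactonisation of 2-methylene-1,4-diols, with C13 and C14 unchanged.

Step 26
Reactants: 42 C2-O-PMB ether
Product: 43 CNP0127975.1, (2S,3S,12S,13R,14R,6Z,10Z)-3,12-diacetoxy-2-hydroxycembra-6,10,15(17)-trien-16,13-olide (route numbering)
Conditions: DDQ, CH2Cl2-pH 7 buffer, 0 °C
Reagents that add atoms: none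
Why: Oxidative PMB cleavage with DDQ (hydride abstraction to the oxocarbenium ion, then hydrolysis) at buffered neutral pH frees C2-OH without acetyl migration from C3-O and without touching the alkenes, the acetates or the methylene lactone.

**Compound list**

1 | (S)-(+)-carvone | CC1=CC[C@@H](CC1=O)C(C)=C | starting material
2 | (5S)-10-chlorocarvone | CC1=CC[C@@H](CC1=O)C(=C)CCl | intermediate
3 | (5S)-10-acetoxycarvone (not isolated) | CC1=CC[C@@H](CC1=O)C(=C)COC(C)=O | intermediate
4 | (5S)-10-hydroxycarvone | CC1=CC[C@@H](CC1=O)C(=C)CO | intermediate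
5 | (5S)-10-(TBSO)carvone | CC1=CC[C@@H](CC1=O)C(=C)CO[Si](C)(C)C(C)(C)C | intermediate
6 | lithium cross-conjugated dienolate of 5 (not isolated) | CC1=CC[C@@H](C=C1[O-])C(=C)CO[Si](C)(C)C(C)(C)C.[Li+] | intermediate
7 | (5R,6R)-6-hydroxy-10-(TBSO)carvone | O[C@@H]1[C@@H](C(=C)CO[Si](C)(C)C(C)(C)C)CC=C(C)C1=O | intermediate
8 | (5R,6R)-6,10-bis(TBSO)carvone | CC(C)(C)[Si](C)(C)O[C@@H]1[C@@H](C(=C)CO[Si](C)(C)C(C)(C)C)CC=C(C)C1=O | intermediate
9 | (1S,3R,4R,6S)-epoxy ketone | CC(C)(C)[Si](C)(C)O[C@@H]1[C@@H](C(=C)CO[Si](C)(C)C(C)(C)C)C[C@@H]2O[C@]2(C)C1=O | intermediate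
10 | hydrazone of 9 (not isolated) | CC(C)(C)[Si](C)(C)O[C@@H]1[C@@H](C(=C)CO[Si](C)(C)C(C)(C)C)C[C@@H]2O[C@]2(C)C1=NN | intermediate
11 | (1S,4S,5R)-transposed allylic alcohol | CC(C)(C)[Si](C)(C)O[C@@H]1[C@@H](C(=C)CO[Si](C)(C)C(C)(C)C)C[C@H](O)C(C)=C1 | intermediate
12 | (1S,2S,4R,5R,6R)-syn-epoxy alcohol | CC(C)(C)[Si](C)(C)O[C@@H]1[C@@H](C(=C)CO[Si](C)(C)C(C)(C)C)C[C@H](O)[C@]2(C)O[C@H]12 | intermediate
13 | PMB ether of 12 | CC(C)(C)[Si](C)(C)O[C@@H]1[C@@H](C(=C)CO[Si](C)(C)C(C)(C)C)C[C@H](OCc3ccc(OC)cc3)[C@]2(C)O[C@H]12 | intermediate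
14 | (2S,3S,12R,13R,14R)-C3,C12 trans-diol, route numbering (not isolated) | CC(C)(C)[Si](C)(C)O[C@@H]1[C@@H](C(=C)CO[Si](C)(C)C(C)(C)C)C[C@H](OCc2ccc(OC)cc2)[C@@](C)(O)[C@@H]1O | intermediate
15 | (2R,3R,5S)-keto aldehyde | CC(C)(C)[Si](C)(C)O[C@@H](C=O)[C@@H](C(=C)CO[Si](C)(C)C(C)(C)C)C[C@H](OCc1ccc(OC)cc1)C(C)=O | intermediate
16 | (3S,5R,6R)-hydroxy ketone | CC(C)(C)[Si](C)(C)O[C@@H](CO)[C@@H](C(=C)CO[Si](C)(C)C(C)(C)C)C[C@H](OCc1ccc(OC)cc1)C(C)=O | intermediate
17 | (2R,3R,5S)-methyl ketone pivalate | CC(C)(C)[Si](C)(C)O[C@@H](COC(=O)C(C)(C)C)[C@@H](C(=C)CO[Si](C)(C)C(C)(C)C)C[C@H](OCc1ccc(OC)cc1)C(C)=O | intermediate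
18 | 3-bromopropan-1-ol | OCCCBr | starting material
19 | (3-bromopropoxy)triethylsilane | BrCCCO[Si](CC)(CC)CC | intermediate
20 | 5-methyl-2,3-dihydrofuran | CC1=CCCO1 | starting material
21 | [3-(triethylsilyloxy)propyl]magnesium bromide (not isolated) | Br[Mg]CCCO[Si](CC)(CC)CC | intermediate
22 | (Z)-4-methyl-7-(triethylsilyloxy)hept-3-en-1-ol | OCC/C=C(/C)CCCO[Si](CC)(CC)CC | intermediate
23 | (Z)-homoallylic iodide, C4 to C10 | ICC/C=C(/C)CCCO[Si](CC)(CC)CC | intermediate
24 | (Z)-homoallyllithium (not isolated) | [Li]CC/C=C(/C)CCCO[Si](CC)(CC)CC | intermediate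
25 | (Z)-homoallylmagnesium bromide (not isolated) | Br[Mg]CC/C=C(/C)CCCO[Si](CC)(CC)CC | intermediate
26 | (2S,3S,13R,14R,6Z)-C3 tertiary alcohol with C10-OTES, route numbering | CC(C)(C)[Si](C)(C)O[C@@H](COC(=O)C(C)(C)C)[C@@H](C(=C)CO[Si](C)(C)C(C)(C)C)C[C@H](OCc1ccc(OC)cc1)[C@@](C)(O)CC/C=C(/C)CCCO[Si](CC)(CC)CC | intermediate
27 | C10 primary alcohol | CC(C)(C)[Si](C)(C)O[C@@H](COC(=O)C(C)(C)C)[C@@H](C(=C)CO[Si](C)(C)C(C)(C)C)C[C@H](OCc1ccc(OC)cc1)[C@@](C)(O)CC/C=C(/C)CCCO | intermediate
28 | C10 aldehyde | CC(C)(C)[Si](C)(C)O[C@@H](COC(=O)C(C)(C)C)[C@@H](C(=C)CO[Si](C)(C)C(C)(C)C)C[C@H](OCc1ccc(OC)cc1)[C@@](C)(O)CC/C=C(/C)CCC=O | intermediate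
29 | ethyltriphenylphosphonium iodide | CC[P+](c1ccccc1)(c1ccccc1)c1ccccc1.[I-] | starting material
30 | ethylidenetriphenylphosphorane (not isolated) | CC=P(c1ccccc1)(c1ccccc1)c1ccccc1 | intermediate
31 | (1-iodoethyl)triphenylphosphonium iodide (not isolated) | CC(I)[P+](c1ccccc1)(c1ccccc1)c1ccccc1.[I-] | intermediate
32 | (1-iodoethylidene)triphenylphosphorane (not isolated) | CC(I)=P(c1ccccc1)(c1ccccc1)c1ccccc1 | intermediate
33 | (6Z,10Z)-vinyl iodide pivalate | CC(C)(C)[Si](C)(C)O[C@@H](COC(=O)C(C)(C)C)[C@@H](C(=C)CO[Si](C)(C)C(C)(C)C)C[C@H](OCc1ccc(OC)cc1)[C@@](C)(O)CC/C=C(/C)CC/C=C(/C)I | intermediate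
34 | (6Z,10Z)-vinyl iodide C12 primary alcohol | CC(C)(C)[Si](C)(C)O[C@@H](CO)[C@@H](C(=C)CO[Si](C)(C)C(C)(C)C)C[C@H](OCc1ccc(OC)cc1)[C@@](C)(O)CC/C=C(/C)CC/C=C(/C)I | intermediate
35 | seco (Z)-vinyl iodide aldehyde | CC(C)(C)[Si](C)(C)O[C@@H](C=O)[C@@H](C(=C)CO[Si](C)(C)C(C)(C)C)C[C@H](OCc1ccc(OC)cc1)[C@@](C)(O)CC/C=C(/C)CC/C=C(/C)I | intermediate
36 | (Z)-alkenylchromium(III) dichloride (not isolated) | CC(C)(C)[Si](C)(C)O[C@@H](C=O)[C@@H](C(=C)CO[Si](C)(C)C(C)(C)C)C[C@H](OCc1ccc(OC)cc1)[C@@](C)(O)CC/C=C(/C)CC/C=C(/C)[Cr](Cl)Cl | intermediate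
37 | 14-membered carbocycle, (12S)-C12-OH and C3-OH | CC(C)(C)[Si](C)(C)O[C@@H]1[C@@H](C(=C)CO[Si](C)(C)C(C)(C)C)C[C@H](OCc2ccc(OC)cc2)[C@@](C)(O)CC/C=C(/C)CC/C=C(/C)[C@@H]1O | intermediate
38 | C3,C12-diacetate | CC(C)(C)[Si](C)(C)O[C@@H]1[C@@H](C(=C)CO[Si](C)(C)C(C)(C)C)C[C@H](OCc2ccc(OC)cc2)[C@@](C)(OC(C)=O)CC/C=C(/C)CC/C=C(/C)[C@@H]1OC(C)=O | intermediate
39 | C13/C16 diol | O[C@@H]1[C@@H](C(=C)CO)C[C@H](OCc2ccc(OC)cc2)[C@@](C)(OC(C)=O)CC/C=C(/C)CC/C=C(/C)[C@@H]1OC(C)=O | intermediate
40 | C13-hydroxy C16-enal (not isolated) | O[C@@H]1[C@@H](C(=C)C=O)C[C@H](OCc2ccc(OC)cc2)[C@@](C)(OC(C)=O)CC/C=C(/C)CC/C=C(/C)[C@@H]1OC(C)=O | intermediate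
41 | α-methylene lactol, anomeric centre undefined (not isolated) | C=C1C(O)O[C@@H]2[C@@H]1C[C@H](OCc3ccc(OC)cc3)[C@@](C)(OC(C)=O)CC/C=C(/C)CC/C=C(/C)[C@@H]2OC(C)=O | intermediate
42 | C2-O-PMB ether of the target | C=C1C(=O)O[C@@H]2[C@@H]1C[C@H](OCc3ccc(OC)cc3)[C@@](C)(OC(C)=O)CC/C=C(/C)CC/C=C(/C)[C@@H]2OC(C)=O | intermediate
43 | CNP0127975.1 | C=C1C(=O)O[C@@H]2[C@@H]1C[C@H](O)[C@@](C)(OC(C)=O)CC/C=C(/C)CC/C=C(/C)[C@@H]2OC(C)=O | target

**Count and risks**

Total steps: 26. Longest linear sequence: 23 (steps 1-12 and 16-26). The C4-C10 iodide takes 3 steps (13-15).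

**Step 22.**
- **Risk:** Intermolecular coupling and proto-deiodination compete with ring closure. The conformation of the forming 14-membered ring may also override the Felkin-Anh bias, so that facial selectivity at C12 is poor.
- **Fallback (from 35, back at 37):** The chromium closure is used only to make the ring. The carbinol mixture, 37 together with its C12 epimer F1, is oxidised with Dess-Martin periodinane to the macrocyclic (Z)-enone F2. C12 is then set by a Corey-Bakshi-Shibata 1,2-reduction. Here the enantiomer of the oxazaborolidine, chosen by a trial with both antipodes, picks the carbonyl face rather than the ring conformation, and this returns 37.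

**Step 14.**
- **Risk:** β-Hydride elimination from the alkylnickel intermediate (net reduction of the C-O bond), partial loss of alkene geometry, and silyl transfer to the magnesium alkoxide at the elevated temperature can all erode the coupling.
- **Fallback (from Grignard reagent 21, back at 22):** The alkene is built by syn-carbocupration instead of C-O activation. Reagent 21, prepared in Et2O, is transmetallated with CuBr·SMe2 to the alkylcopper reagent F3. This adds syn across propyne, with the alkyl group going to the internal carbon, to give the (Z)-alkenylcopper F4. After activation as the mixed pentynyl cuprate, F4 opens ethylene oxide to deliver 22. The geometry is then fixed by syn addition to an alkyne.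

**Step 10.**
- **Risk:** The oxirane is flanked by two electron-withdrawing C-O bonds and may open slowly. The trans-diaxial glycol may be reluctant to form a cyclic periodate. The longer acid exposure that results invites loss of the primary allylic silyl ether.
- **Fallback (from 13, back at 15):** The two events are separated and the oxidant is changed to one that needs no cyclic ester. The oxirane is hydrolysed with catalytic HClO4 in cold aqueous THF and the trans-diol 14 is isolated. It is then cut by Criegee glycol cleavage with Pb(OAc)4 over K2CO3 in benzene. The same C12-C3 bond is broken, and no compound outside the list is made (F0).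

**Further compounds**

F1 | step 22 | C12 epimer (12R) of macrocycle 37 | CC(C)(C)[Si](C)(C)O[C@@H]1[C@@H](C(=C)CO[Si](C)(C)C(C)(C)C)C[C@H](OCc2ccc(OC)cc2)[C@@](C)(O)CC/C=C(/C)CC/C=C(/C)[C@H]1O
F2 | step 22 | macrocyclic (Z)-C12 enone | CC(C)(C)[Si](C)(C)O[C@@H]1[C@@H](C(=C)CO[Si](C)(C)C(C)(C)C)C[C@H](OCc2ccc(OC)cc2)[C@@](C)(O)CC/C=C(/C)CC/C=C(/C)C1=O
F3 | step 14 | [3-(triethylsilyloxy)propyl]copper | [Cu]CCCO[Si](CC)(CC)CC
F4 | step 14 | (Z)-[2-methyl-5-(triethylsilyloxy)pent-1-en-1-yl]copper | [Cu]/C=C(/C)CCCO[Si](CC)(CC)CC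
F0 | step 10 | none | none
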